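The earlier runs and the new flask stem from a simulated flask for an exercise.

L is the product I want from this flask, and in hours and charges the question is how much of the charge stays outside L once the flask stops moving.

| setting | oak | maple | flask |
|---|---|---|---|
| G | 0.84 M | 1.3 M | 0.60 M |
| remark | run made earlier | run made earlier |  |
| time |  |  | 2.5 h |

| run | time / min | G / % | L / % | D / % |
|---|---|---|---|---|
| oak | 8.00 | 15.7 | 57.3 | 25.4 |
| oak | 15.0 | 5.9 | 81.4 | 12.9 |
| oak | 25.0 | 2.2 | 91.7 | 4.8 |
| oak | 50.0 | 0.6 | 96.1 | 2.7 |
| oak | 90.0 | 0.7 | 95.8 | 3.3 |
| maple | 20.0 | 3.6 | 90.8 | 6.5 |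
| maple | 40.0 | 1.8 | 97.0 | 1.8 |
| maple | 50.0 | 0.8 | 98.1 | 3.0 |
| maple | 80.0 | 0.3 | 97.0 | 2.4 |
| maple | 90.0 | 0.1 | 97.4 | 2.3 |

(standard deviation of a reading: 0.5 percentage points)

- at 2.5 h, what has stopped the reaction, if anything has (it is still moving / forward and back rates have come level)
- conversion of G at 2.5 h
- amount of L at 2.5 h, in percent of the G charged
- amount of D at 2.5 h, in percent of the G charged

- a reading or a percentage of L counts all its forms, free or not
- the reaction counts as stopped when no species that holds the G changes by six tenths of a point or more over the second half of the time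
- a reading of G is of its free form alone

I reckon on a ladder of times, in logarithms, from the quickest rung up.

1. In the oak run, G drops from 15.7% to 5.9% between 8.00 min and 15.0 min, a half-life of about 4.96 min.

2. Over the same interval D comes down more slowly, with a half-life of about 7.16 min.

3. By 50.0 min the oak readings are flat within scatter, and the maple readings are flat from 50.0 min.

4. The flask gets 2.5 h, far longer than that half-life of D. If the half-life holds there, a gap shrinks by 6.31 powers of ten. I expect forward and back rates level: thermodynamic control, not kinetic.

5. So the height of the plateau is what counts. I plot log percentage against log charge and read the fall, the slope with its sign turned: a fall of zero means a fixed percentage, a fall of one a fixed concentration. G reads 1.11. D reads 0.357, but loosely, since its plateaus differ by 0.43 percentage points against a scatter of 0.5 points per reading.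

6. I take a fall of one for both. My working quantity is 29.3 mM, the plateau concentration cD: plateau percentage times charge, averaged over both runs. The same product for G gives cG = 5.33 mM.

7. One division each for the flask gives D 4.88%, conversion 99.1% and L 94.2%.

The forecast says forward and back rates have come level, conversion 99%, L 95.5% and D 3.5%, on the ground that “dilution leaves more G and D”. Its D is lower than mine.

The flask gives forward and back rates have come level, conversion 98.3%, L 93.7% and D 4.60%.

    D ⇌ G (k = 0.00140 s⁻¹)
    J ⇌ L, rate k2*(cs2 - [L]) while solid is left; crystals form when [L] > cs2 (solubility = 12.0 mM, k = 0.0490 s⁻¹)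
    G + L ⇌ Q, settled at all times (K = 1.90 M⁻¹)
    L ⇌ D (K = 2.30, k = 0.00850 s⁻¹)
    G ⇌ L (K = 1.20, k = 0.00140 s⁻¹)

In the flask, D stands at 4.60% after 1.25 h and at 4.60% after 2.50 h. Dividing cD by the charge gave 4.88% for this flask. For the neighbour charged with 0.36 M of G, the same division gives 8.14%, and that flask holds 7.67% of D at 2.50 h.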